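The runs are calculated with made-up constants; noise was put on by code.

Slowness came first: in 6.00 h the summer run lost 42.0% of its substrate and the winter run 43.0%, although their nucleophile charges differ, so I took one first-order constant from the summer run, 0.0908 h⁻¹.

| setting | winter | summer | zeta | alpha |
|---|---|---|---|---|
| substrate | 0.050 M | 0.050 M | 0.20 M | 0.050 M |
| first nucleophile | 4.5 equiv | 3 equiv | 3.00 equiv | 3.00 equiv |
| second nucleophile | 1.5 equiv | 0.75 equiv | 1.50 equiv | 1.50 equiv |
| protic impurity | 0.025 M | 0.025 M | 0.0800 M | 0.0250 M |
| remark | run made earlier | run made earlier |  |  |
| time |  |  | 30 h | 30 h |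

| run | time / h | target / % | substrate / % |
|---|---|---|---|
| winter | 0.417 | 3 | 95 |
| winter | 1.33 | 6 | 88 |
| winter | 2.00 | 5 | 82 |
| winter | 3.00 | 6 | 76 |
| winter | 5.00 | 15 | 66 |
| winter | 6.00 | 18 | 57 |
| summer | 1.00 | 3 | 90 |
| summer | 2.00 | 7 | 82 |
| summer | 3.00 | 12 | 75 |
| summer | 4.00 | 15 | 69 |
| summer | 5.00 | 18 | 63 |
| summer | 6.00 | 20 | 58 |

(each reading ± 1.5 percentage points)

- which of the two ends with the higher amount of target, in percent of the substrate charged ("neither" if they lie within 2 percentage points) (zeta / alpha / neither)
- target at the end, in percent of the substrate charged, zeta
- target at the end, in percent of the substrate charged, alpha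

- the earlier runs were read with a standard deviation of 1.5 percentage points
- where the amount of substrate changes, what is given in equivalents or mol% on it follows
- no earlier run changes the charge of protic impurity; that part of a forecast is a guess

How much substrate goes by 30 h? That constant gave 93.4% lost, if it holds at 0.20 M, which no run tests.

What share of that becomes target? At the last reading, target over the other substrate lost was 0.720 in the winter run, at a charged ratio of first to second nucleophile of 3.00. In the summer run it was 0.909, at a ratio of 4.00. Dividing gave 0.240 and 0.227, close together for readings with a scatter of 1.5 percentage points. Their mean, 0.234, is the capture odds g, an apparent selectivity factor read from these runs: target formed per substrate lost any other way, divided by that charged ratio.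

Zeta and alpha share the ratio 2.00, lower than either run, so this is an extrapolation, and g holds no term for 0.20 M. It gave odds of 0.467, a target share of 31.8%, and 29.8% target in both flasks. The impurity stayed a guess: taken one for one, it would remove 13.3% of the first nucleophile in zeta and 16.7% in alpha. I expected a tie.

The forecast stood higher: 55% for zeta, 48% for alpha, with zeta ahead, holding that “Changing the nucleophile charges has little visible effect on selectivity”.

Zeta ended at 34.2% target and alpha at 34.1%, so the answer was neither. The constants behind the flask were these.

    second nucleophile + intermediate → other capture product (k = 26.0 M⁻¹ min⁻¹)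
    substrate ⇌ intermediate (K = 0.0430, k = 9.60 × 10⁻⁴ min⁻¹)
    first nucleophile + intermediate → target (k = 19.0 M⁻¹ min⁻¹)
    intermediate → side product (k = 0.00240 min⁻¹)
    substrate ⇌ dormant form (K = 5.10, k = 5.80 × 10⁻⁴ min⁻¹)
    first nucleophile + protic impurity → quenched reagent (k = 0.0260 M⁻¹ min⁻¹)

Beside that target, zeta held 26.0% of other capture product. With zeta's 91.8% of substrate lost, my g gave 29.2% target, and zeta's own figures give a g of 0.297. In the neighbour, zeta with 6.00 equiv of second nucleophile, the ratio falls to 0.500. That g, with 91.8% of substrate lost, gives 11.9% target, and that flask held 14.7%.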